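**Plan**
1. Retrosynthesis: the six phenols are unmasked last from benzyl ethers. Ring C of the flavanone is then cut at two bonds of one annulation, O1–C8a and C4–C4a, which removes ring A as 3,5-bis(benzyloxy)benzyne and leaves an acyclic (S)-β-silyloxy nitrile on ring B.
2. The biaryl bond between C3' of ring B and C8 of the flavone unit is cut next (Suzuki–Miyaura coupling). The carbinol is traced back to a β-ketonitrile.
3. Forward order: the flavone unit comes intact from apigenin (benzylation, C8 iodination). Ring B comes from methyl 3-bromo-4-hydroxybenzoate (benzylation, cyanomethyl ketone, asymmetric transfer hydrogenation, silylation, borylation). The two are joined, and the annulation then adds ring A and closes ring C in one operation before hydrogenolysis.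
4. Enabling feature: ring A is a phloroglucinol ring in which C4a and C8a are adjacent and C5, next to C4a, carries oxygen. It therefore maps onto a 3-alkoxyaryne C4a≡C8a whose C5 substituent sends an oxygen nucleophile to C8a and leaves the carbanion on C4a, within reach of the nitrile carbon C4 through C8a–O1–C2–C3.
5. Stereochemistry: the only stereocenter, C2 (S), is set by RuCl[(S,S)-TsDPEN](p-cymene) transfer hydrogenation of the aryl ketone. Its C–O bond is never broken afterwards, so the annulation proceeds with retention.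

Key step: step 11

Remark: unprimed locants refer to the flavanone unit and primed locants to its ring B; iodination of the 5,7-dialkoxyflavone is taken to occur at C8, the usual site of halogenation in this class.

**Step 1**
Reactants: 1 apigenin
Product: 2 5,7-bis(benzyloxy)-2-(4-benzyloxyphenyl)-4H-chromen-4-one
Conditions: BnBr (4.5 equiv), K2CO3, DMF, 80 °C
Reagents that add atoms: benzyl bromide, BrCc1ccccc1
Why: Williamson etherification of the three phenoxides, run with excess halide in hot DMF because the 5-OH is hydrogen-bonded to the C4 carbonyl and reacts last.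

**Step 2**
Reactants: 2 5,7-bis(benzyloxy)-2-(4-benzyloxyphenyl)-4H-chromen-4-one
Product: 3 5,7-bis(benzyloxy)-2-(4-benzyloxyphenyl)-8-iodo-4H-chromen-4-one
Conditions: NIS (1.05 equiv), TFA (cat.), MeCN/CH2Cl2, 0 °C to rt
Reagents that add atoms: N-iodosuccinimide, O=C1CCC(=O)N1I
Why: Electrophilic aromatic iodination at C8, which is ortho to the ring oxygen and the 7-benzyloxy group, para to the 5-benzyloxy group, and less crowded than C6 between two benzyloxy groups.

**Step 3**
Reactants: 4 methyl 3-bromo-4-hydroxybenzoate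
Product: 5 methyl 4-(benzyloxy)-3-bromobenzoate
Conditions: BnBr, K2CO3, acetone, reflux
Reagents that add atoms: benzyl bromide, BrCc1ccccc1
Why: Williamson etherification of an unhindered phenol.

**Step 4**
Reactants: 5 methyl 4-(benzyloxy)-3-bromobenzoate
Product: 6 3-[4-(benzyloxy)-3-bromophenyl]-3-oxopropanenitrile
Conditions: MeCN (2.2 equiv), n-BuLi (2.2 equiv), THF, –78 °C; then 5, –78 to –40 °C; then 1 M HCl
Reagents that add atoms: acetonitrile, CC#N
Why: Claisen-type acylation of lithiated acetonitrile by the ester, in which the second equivalent of anion deprotonates the β-ketonitrile and so stops double addition, and no butyllithium remains to exchange the aryl bromide.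

**Step 5**
Reactants: 6 3-[4-(benzyloxy)-3-bromophenyl]-3-oxopropanenitrile
Product: 7 (3S)-3-[4-(benzyloxy)-3-bromophenyl]-3-hydroxypropanenitrile
Conditions: RuCl[(S,S)-TsDPEN](p-cymene) (1 mol %), HCO2H/Et3N (5:2), EtOAc, 25 °C
Reagents that add atoms: none
Why: Noyori–Ikariya asymmetric transfer hydrogenation, in which the (S,S) ligand directs hydride to the ketone face that gives the (S)-carbinol (the same sense as for benzoylacetonitrile and acetophenone), setting the later C2.

**Step 6**
Reactants: 7 (3S)-3-[4-(benzyloxy)-3-bromophenyl]-3-hydroxypropanenitrile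
Product: 8 (3S)-3-[4-(benzyloxy)-3-bromophenyl]-3-(triethylsilyloxy)propanenitrile
Conditions: TESCl, imidazole, DMF, 0 °C to rt
Reagents that add atoms: chlorotriethylsilane, CC[Si](Cl)(CC)CC
Why: Silylation of the secondary alcohol, which protects the carbinol from retro-addition and oxidation in steps 7 and 8 and serves as the fluoride-labile latent alkoxide of step 11.

**Step 7**
Reactants: 8 (3S)-3-[4-(benzyloxy)-3-bromophenyl]-3-(triethylsilyloxy)propanenitrile
Product: 9 (3S)-3-[4-(benzyloxy)-3-(4,4,5,5-tetramethyl-1,3,2-dioxaborolan-2-yl)phenyl]-3-(triethylsilyloxy)propanenitrile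
Conditions: B2pin2, Pd(dppf)Cl2 (3 mol %), KOAc, 1,4-dioxane, 90 °C
Reagents that add atoms: bis(pinacolato)diboron, CC1(C)OB(OC1(C)C)B1OC(C)(C)C(C)(C)O1
Why: Miyaura borylation of the aryl bromide, in which the weak acetate base leaves the nitrile and silyl ether untouched.

**Step 8**
Reactants: 9 (3S)-3-[4-(benzyloxy)-3-(4,4,5,5-tetramethyl-1,3,2-dioxaborolan-2-yl)phenyl]-3-(triethylsilyloxy)propanenitrile; 3 5,7-bis(benzyloxy)-2-(4-benzyloxyphenyl)-8-iodo-4H-chromen-4-one
Product: 10 (3S)-3-{4-(benzyloxy)-3-[5,7-bis(benzyloxy)-2-(4-benzyloxyphenyl)-4-oxo-4H-chromen-8-yl]phenyl}-3-(triethylsilyloxy)propanenitrile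
Conditions: Pd(OAc)2 (5 mol %), SPhos (10 mol %), K3PO4, toluene/H2O (10:1), 90 °C
Reagents that add atoms: none
Why: Suzuki–Miyaura coupling, in which the bulky electron-rich biarylphosphine allows the di-ortho-substituted iodide and the ortho-alkoxy boronate to give the tri-ortho-substituted biaryl without touching the silyl-protected stereocenter.

**Step 9**
Reactants: 11 3,5-bis(benzyloxy)phenol
Product: 12 3,5-bis(benzyloxy)-2-bromophenol
Conditions: NBS, CH2Cl2, –78 °C
Reagents that add atoms: N-bromosuccinimide, O=C1CCC(=O)N1Br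
Why: Electrophilic bromination should go mainly to one of the two equivalent positions ortho to the hydroxyl, the site between the two benzyloxy groups being more hindered; a minor 4-bromo isomer would be removed by chromatography.

**Step 10**
Reactants: 12 3,5-bis(benzyloxy)-2-bromophenol
Product: 15 3,5-bis(benzyloxy)-2-(trimethylsilyl)phenyl trifluoromethanesulfonate, via aryl trimethylsilyl ether 13 (not isolated), via lithium 2-silylphenoxide 14 (not isolated)
Conditions: HMDS, THF, 65 °C, then evaporation; n-BuLi, THF, –78 °C; Tf2O, –78 to 0 °C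
Reagents that add atoms: hexamethyldisilazane, C[Si](C)(C)N[Si](C)(C)C; trifluoromethanesulfonic anhydride, O=S(=O)(OS(=O)(=O)C(F)(F)F)C(F)(F)F
Why: O-silylation, bromine–lithium exchange with 1,3 oxygen-to-carbon silyl shift (retro-Brook rearrangement) and triflation of the lithium phenoxide, the standard one-flask route to ortho-silylaryl triflates as aryne precursors.

**Step 11**
Reactants: 10 (3S)-3-{4-(benzyloxy)-3-[5,7-bis(benzyloxy)-2-(4-benzyloxyphenyl)-4-oxo-4H-chromen-8-yl]phenyl}-3-(triethylsilyloxy)propanenitrile; 15 3,5-bis(benzyloxy)-2-(trimethylsilyl)phenyl trifluoromethanesulfonate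
Product: 20 (2S)-5,7-bis(benzyloxy)-2-{4-(benzyloxy)-3-[5,7-bis(benzyloxy)-2-(4-benzyloxyphenyl)-4-oxo-4H-chromen-8-yl]phenyl}chroman-4-one, via 3,5-bis(benzyloxy)benzyne 16 (not isolated), via potassium alkoxide 17 (not isolated), via C4a aryl anion 18 (not isolated), via potassium ketiminate 19 (not isolated)
Conditions: KF (4 equiv), 18-crown-6, THF, 25 °C, 15 (1.5 equiv) added over 2 h; then 1 M aq. HCl, THF, 25–40 °C
Reagents that add atoms: water, O
Why: Proposed new method: fluoride cleaves the O–Si bond of 10 to the proton-free alkoxide 17 and converts 15 into aryne 16; the alkoxide oxygen adds to the aryne carbon remote from the flanking benzyloxy group (the later C8a), which leaves the carbanion of 18 on C4a, and this carbanion adds to the nitrile carbon C4 to give ketiminate 19, which the acid quench hydrolyses to the ketone. The closest known reaction type is the fluoride-induced annulation of arynes by ortho-hydroxyaryl or ortho-aminoaryl esters, ketones and nitriles, which gives xanthones and acridines through the same heteroatom arylation followed by capture of the aryl anion, together with the O-arylation of aliphatic alcohols by arynes; an aliphatic secondary alkoxide carrying a β-nitrile has not been used in this way. Ring C closes in the 6-exo-dig mode (C4a carbanion onto C≡N across C8a–O1–C2–C3) after the intermolecular O1–C8a bond formation. No new stereocenter arises: the C2–O bond made in step 5 is never broken, so C2 stays (S) by retention, and C4 remains an N-metalated imine until the quench, which withholds the enolisable ketone whose base-induced ring opening would racemise C2. The step needs regioselective addition to the unsymmetrical aryne and ring closure faster than proton transfer to the aryl anion: the C5 benzyloxy group polarises and distorts the aryne so that nucleophiles enter at the distal carbon, the silyl ether releases the alkoxide without any O–H proton, and the only carbon acid within reach (C3–H) should give up its proton more slowly than the carbanion adds to the nitrile.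

**Step 12**
Reactants: 20 (2S)-5,7-bis(benzyloxy)-2-{4-(benzyloxy)-3-[5,7-bis(benzyloxy)-2-(4-benzyloxyphenyl)-4-oxo-4H-chromen-8-yl]phenyl}chroman-4-one
Product: 21 (2S)-2,3-dihydroamentoflavone, 8-{5-[(2S)-5,7-dihydroxy-4-oxochroman-2-yl]-2-hydroxyphenyl}-5,7-dihydroxy-2-(4-hydroxyphenyl)-4H-chromen-4-one
Conditions: H2 (1 atm), Pd/C, THF/MeOH, 25 °C
Reagents that add atoms: none
Why: Hydrogenolysis of the six aryl benzyl ethers under neutral conditions, which cannot open ring C by enolisation, so C2 keeps its configuration; hydrogen uptake is followed so that the reaction is stopped before the pyranone double bond or the benzylic C2–O1 bond is attacked.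

**Compound list**
1 | apigenin | O=c1cc(-c2ccc(O)cc2)oc2cc(O)cc(O)c12 | starting material
2 | 5,7-bis(benzyloxy)-2-(4-benzyloxyphenyl)-4H-chromen-4-one | O=c1cc(-c2ccc(OCc3ccccc3)cc2)oc2cc(OCc3ccccc3)cc(OCc3ccccc3)c12 | intermediate
3 | 5,7-bis(benzyloxy)-2-(4-benzyloxyphenyl)-8-iodo-4H-chromen-4-one | O=c1cc(-c2ccc(OCc3ccccc3)cc2)oc2c(I)c(OCc3ccccc3)cc(OCc3ccccc3)c12 | intermediate
4 | methyl 3-bromo-4-hydroxybenzoate | COC(=O)c1ccc(O)c(Br)c1 | starting material
5 | methyl 4-(benzyloxy)-3-bromobenzoate | COC(=O)c1ccc(OCc2ccccc2)c(Br)c1 | intermediate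
6 | 3-[4-(benzyloxy)-3-bromophenyl]-3-oxopropanenitrile | N#CCC(=O)c1ccc(OCc2ccccc2)c(Br)c1 | intermediate
7 | (3S)-3-[4-(benzyloxy)-3-bromophenyl]-3-hydroxypropanenitrile | N#CC[C@@H](c1ccc(OCc2ccccc2)c(Br)c1)O | intermediate
8 | (3S)-3-[4-(benzyloxy)-3-bromophenyl]-3-(triethylsilyloxy)propanenitrile | N#CC[C@@H](c1ccc(OCc2ccccc2)c(Br)c1)O[Si](CC)(CC)CC | intermediate
9 | (3S)-3-[4-(benzyloxy)-3-(4,4,5,5-tetramethyl-1,3,2-dioxaborolan-2-yl)phenyl]-3-(triethylsilyloxy)propanenitrile | N#CC[C@@H](c1ccc(OCc2ccccc2)c(B2OC(C)(C)C(C)(C)O2)c1)O[Si](CC)(CC)CC | intermediate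
10 | (3S)-3-{4-(benzyloxy)-3-[5,7-bis(benzyloxy)-2-(4-benzyloxyphenyl)-4-oxo-4H-chromen-8-yl]phenyl}-3-(triethylsilyloxy)propanenitrile | N#CC[C@@H](c1ccc(OCc2ccccc2)c(-c2c(OCc3ccccc3)cc(OCc3ccccc3)c3c(=O)cc(-c4ccc(OCc5ccccc5)cc4)oc23)c1)O[Si](CC)(CC)CC | intermediate
11 | 3,5-bis(benzyloxy)phenol | Oc1cc(OCc2ccccc2)cc(OCc2ccccc2)c1 | starting material
12 | 3,5-bis(benzyloxy)-2-bromophenol | Oc1cc(OCc2ccccc2)cc(OCc2ccccc2)c1Br | intermediate
13 | [3,5-bis(benzyloxy)-2-bromophenoxy]trimethylsilane | C[Si](C)(C)Oc1cc(OCc2ccccc2)cc(OCc2ccccc2)c1Br | intermediate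
14 | lithium 3,5-bis(benzyloxy)-2-(trimethylsilyl)phenoxide | [Li+].[O-]c1cc(OCc2ccccc2)cc(OCc2ccccc2)c1[Si](C)(C)C | intermediate
15 | 3,5-bis(benzyloxy)-2-(trimethylsilyl)phenyl trifluoromethanesulfonate | C[Si](C)(C)c1c(OS(=O)(=O)C(F)(F)F)cc(OCc2ccccc2)cc1OCc1ccccc1 | intermediate
16 | 3,5-bis(benzyloxy)benzyne (1,2-didehydro-3,5-bis(benzyloxy)benzene) | C1#CC(OCc2ccccc2)=CC(OCc2ccccc2)=C1 | intermediate
17 | potassium (1S)-1-{4-(benzyloxy)-3-[5,7-bis(benzyloxy)-2-(4-benzyloxyphenyl)-4-oxo-4H-chromen-8-yl]phenyl}-2-cyanoethanolate (alkoxide of desilylated 10) | [K+].N#CC[C@@H](c1ccc(OCc2ccccc2)c(-c2c(OCc3ccccc3)cc(OCc3ccccc3)c3c(=O)cc(-c4ccc(OCc5ccccc5)cc4)oc23)c1)[O-] | intermediate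
18 | potassium 2-[(1S)-1-aryl-2-cyanoethoxy]-4,6-bis(benzyloxy)phenide, aryl as in 10 (carbanion on the later C4a) | [K+].N#CC[C@@H](c1ccc(OCc2ccccc2)c(-c2c(OCc3ccccc3)cc(OCc3ccccc3)c3c(=O)cc(-c4ccc(OCc5ccccc5)cc4)oc23)c1)Oc1cc(OCc2ccccc2)cc(OCc2ccccc2)[c-]1 | intermediate
19 | potassium salt of (2S)-5,7-bis(benzyloxy)-2-aryl-chroman-4-imine, aryl as in 10 (N-metalated ketimine) | [K+].[N-]=C1C[C@@H](c2ccc(OCc3ccccc3)c(-c3c(OCc4ccccc4)cc(OCc4ccccc4)c4c(=O)cc(-c5ccc(OCc6ccccc6)cc5)oc34)c2)Oc2cc(OCc3ccccc3)cc(OCc3ccccc3)c21 | intermediate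
20 | (2S)-5,7-bis(benzyloxy)-2-{4-(benzyloxy)-3-[5,7-bis(benzyloxy)-2-(4-benzyloxyphenyl)-4-oxo-4H-chromen-8-yl]phenyl}chroman-4-one (hexa-O-benzyl ether of the target) | O=C1C[C@@H](c2ccc(OCc3ccccc3)c(-c3c(OCc4ccccc4)cc(OCc4ccccc4)c4c(=O)cc(-c5ccc(OCc6ccccc6)cc5)oc34)c2)Oc2cc(OCc3ccccc3)cc(OCc3ccccc3)c21 | intermediate
21 | (2S)-2,3-dihydroamentoflavone | O=C1C[C@@H](c2ccc(O)c(-c3c(O)cc(O)c4c(=O)cc(-c5ccc(O)cc5)oc34)c2)Oc2cc(O)cc(O)c21 | target

**Totals**
Total step count: 12. Longest linear sequence: 8 steps (steps 3, 4, 5, 6, 7, 8, 11, 12, from compound 4).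

**Steps most likely to fail**

Step 11. The aryl anion may be protonated before it reaches the nitrile, which would stop the sequence at the open aryl ether. The alkoxide may also fragment by loss of the cyanomethyl anion, which would cost material and, if reversible, enantiopurity. The fallback separates the two bond formations and uses known reactions. It sets out from 10, which is desilylated (TBAF, AcOH, THF, 0 °C) to the free (3S)-alcohol F1. The neutral alcohol is then O-arylated by the aryne from 15 (KF, 18-crown-6, THF, 25 °C), the oxonium proton quenching the aryl anion, to give with retention the (3S)-3-aryl-3-[3,5-bis(benzyloxy)phenoxy]propanenitrile F2. An intramolecular Houben–Hoesch reaction (HCl gas, ZnCl2, Et2O/CH2Cl2, 0 °C) closes the same C4–C4a bond electrophilically at either of the two equivalent ortho positions of the symmetrical phenoxy ring, giving the ketiminium chloride F3. Warm water hydrolyses it, and the route is rejoined at 20.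

Step 12. Hydrogenolysis may run on past debenzylation, cleaving the benzylic C2–O1 bond of ring C or saturating the pyranone double bond of the flavone unit. It may also stall when partly deprotected material precipitates. The fallback replaces reduction by Lewis-acid cleavage: from 20, BCl3 and pentamethylbenzene as cation scavenger in CH2Cl2 at –78 °C should give 21 directly, without a new compound.

Step 8. Transmetalation onto the arylpalladium iodide flanked by two ortho oxygens may be slow enough for protodeboronation of the ortho-alkoxy boronate to take over. The fallback inverts the polarity and omits step 7. From 3, zinc insertion (Zn dust, LiCl, THF, 50 °C) should give the arylzinc iodide F4. Negishi coupling of F4 with bromide 8 (Pd(OAc)2, SPhos, THF, 60 °C) rejoins the route at 10.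

**Further compounds**
F1 | step 11 | (3S)-3-{4-(benzyloxy)-3-[5,7-bis(benzyloxy)-2-(4-benzyloxyphenyl)-4-oxo-4H-chromen-8-yl]phenyl}-3-hydroxypropanenitrile | N#CC[C@@H](c1ccc(OCc2ccccc2)c(-c2c(OCc3ccccc3)cc(OCc3ccccc3)c3c(=O)cc(-c4ccc(OCc5ccccc5)cc4)oc23)c1)O
F2 | step 11 | (3S)-3-{4-(benzyloxy)-3-[5,7-bis(benzyloxy)-2-(4-benzyloxyphenyl)-4-oxo-4H-chromen-8-yl]phenyl}-3-[3,5-bis(benzyloxy)phenoxy]propanenitrile | N#CC[C@@H](c1ccc(OCc2ccccc2)c(-c2c(OCc3ccccc3)cc(OCc3ccccc3)c3c(=O)cc(-c4ccc(OCc5ccccc5)cc4)oc23)c1)Oc1cc(OCc2ccccc2)cc(OCc2ccccc2)c1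
F3 | step 11 | (2S)-5,7-bis(benzyloxy)-2-aryl-chroman-4-iminium chloride, aryl as in 10 | [Cl-].[NH2+]=C1C[C@@H](c2ccc(OCc3ccccc3)c(-c3c(OCc4ccccc4)cc(OCc4ccccc4)c4c(=O)cc(-c5ccc(OCc6ccccc6)cc5)oc34)c2)Oc2cc(OCc3ccccc3)cc(OCc3ccccc3)c21
F0 | step 12 | none | none
F4 | step 8 | [5,7-bis(benzyloxy)-2-(4-benzyloxyphenyl)-4-oxo-4H-chromen-8-yl]zinc iodide | O=c1cc(-c2ccc(OCc3ccccc3)cc2)oc2c([Zn]I)c(OCc3ccccc3)cc(OCc3ccccc3)c12
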